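**Strategy.** The target is cut at the C1–C9 bond of its γ-lactone (ring C1–C9–O8–C7–C10, locants of the 8-oxabicyclo[5.2.1]decane name). C9 is then a carbonate carbon on the C7 oxygen and C1 the α-carbon of the C10 ketone. Because C5–H lies in a 1,3-diketone, the carbonate can be stored as a cyclic enol carbonate between O8 and the C6 enol oxygen. In one operation a ketone enolate at C1 attacks this carbonate and expels the diketonate: the C1–C9 bond forms, the lactone closes and C1 is set from C7. The eight-membered ring of this precursor comes from a cyclohexanone by two-carbon ring expansion.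

Key step: step 13

Remark: the configuration at C5 of the target (the 1,3-diketone methine) is taken to be the thermodynamic one; it is reached by proton equilibration on work-up and is not set kinetically.
Remark: aldehyde 1 is taken as a catalogue compound.

Step 1
Reactants: 1 5-methylhex-4-enal; 2 but-3-en-2-one
Product: 3 (R)-2-(3-methylbut-2-enyl)-5-oxohexanal
Conditions: (R)-2-[diphenyl(trimethylsilyloxy)methyl]pyrrolidine (5 mol%), ethyl 3,4-dihydroxybenzoate (20 mol%), neat, 4 °C
Reagents that add atoms: none
Why: Enamine-catalysed asymmetric Michael addition: the E-enamine of 1 is shielded on one face by the diphenyl(silyloxy)methyl arm of the (R)-pyrrolidine, so the enone adds to the open face and the new centre is set as (R).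

Step 2
Reactants: 3 (R)-2-(3-methylbut-2-enyl)-5-oxohexanal
Product: 4 (R)-4-(3-methylbut-2-enyl)cyclohex-2-en-1-one
Conditions: LiOH (cat.), i-PrOH, rt
Reagents that add atoms: none
Why: Intramolecular aldol condensation of the methyl ketone onto the aldehyde, followed by loss of water, should give the cyclohexenone; ring closure is expected to be faster than enolisation of the aldehyde α-centre, which becomes C4 unchanged.

Step 3
Reactants: 4 (R)-4-(3-methylbut-2-enyl)cyclohex-2-en-1-one; 5 methylmagnesium bromide
Product: 7 (R)-3-methyl-4-(3-methylbut-2-enyl)cyclohex-2-en-1-one, via silyl enol ether 6 (not isolated)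
Conditions: MeMgBr, CuBr·SMe2 (5 mol%), Me3SiCl, THF, −78 °C; then Pd(OAc)2 (10 mol%), O2, DMSO, rt
Reagents that add atoms: methylmagnesium bromide (5), C[Mg]Br
Why: Copper-catalysed conjugate addition with silyl trapping, followed by Saegusa–Ito dehydrogenation of 6, puts the enone back in conjugation with the new methyl group at C3; the C3 centre of 6 becomes trigonal again in 7 and C4 is not touched.

Step 4
Reactants: 7 (R)-3-methyl-4-(3-methylbut-2-enyl)cyclohex-2-en-1-one; 8 5-bromo-2-methylpent-2-ene
Product: 10 (3S,4R)-3-methyl-4-(3-methylbut-2-enyl)-3-(4-methylpent-3-enyl)cyclohexan-1-one, via silyl enol ether 9 (not isolated)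
Conditions: 8, Mg, THF; then CuBr·SMe2 (10 mol%), Me3SiCl, THF, −78 to −30 °C; then HCl (1 M aq.)
Reagents that add atoms: 5-bromo-2-methylpent-2-ene (8, used as its Grignard reagent), CC(C)=CCCBr
Why: Copper-catalysed conjugate addition of the Grignard reagent to the β,β-disubstituted enone, accelerated by Me3SiCl: the nucleophile should enter anti to the neighbouring C4 prenyl group (trans addition on the half-chair), which sets the quaternary centre as (3S) with homoprenyl trans and methyl cis to prenyl.

Step 5
Reactants: 10 (3S,4R)-3-methyl-4-(3-methylbut-2-enyl)-3-(4-methylpent-3-enyl)cyclohexan-1-one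
Product: 11 trimethyl{[(4S,5S)-5-methyl-4-(3-methylbut-2-enyl)-5-(4-methylpent-3-enyl)cyclohex-1-en-1-yl]oxy}silane
Conditions: LiN(i-Pr)2, Me3SiCl, THF, −78 °C
Reagents that add atoms: chlorotrimethylsilane, C[Si](C)(C)Cl
Why: Kinetic enolisation should remove a proton from the C6 methylene, because the C2 methylene is neopentylic and shielded by the quaternary C3, and O-silylation fixes this regiodefined silyl enol ether; no stereocentre is formed.

Step 6
Reactants: 11 the kinetic silyl enol ether; 12 dichloroacetyl chloride
Product: 13 (3S,4S)-8,8-dichloro-3-methyl-4-(3-methylbut-2-enyl)-3-(4-methylpent-3-enyl)-1-(trimethylsilyloxy)bicyclo[4.2.0]octan-7-one (cis-fused, mixture at the two fusion carbons)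
Conditions: Et3N, hexane, rt, slow addition of 12
Reagents that add atoms: dichloroacetyl chloride (12), O=C(Cl)C(Cl)Cl
Why: [2+2] cycloaddition of dichloroketene (formed in the flask from 12 and Et3N) with the electron-rich silyl enol ether, which should react far faster than the two unactivated trisubstituted alkenes; the ketene carbonyl carbon bonds to the enol ether CH, and the two new fusion centres are removed again in step 7.

Step 7
Reactants: 13 the dichlorocyclobutanone
Product: 15 (5S,6R)-5-methyl-6-(3-methylbut-2-enyl)-5-(4-methylpent-3-enyl)cyclooctane-1,3-dione, via dechlorinated cyclobutanone 14 (not isolated)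
Conditions: Zn, AcOH, i-PrOH–H2O, 0 °C to rt
Reagents that add atoms: none
Why: Zinc in acetic acid removes both chlorine atoms to give 14, the silyl ether is then cleaved and the β-hydroxycyclobutanone opens by retro-aldol cleavage of the fusion bond, a two-carbon ring expansion that should give the cyclooctane-1,3-dione.

Step 8
Reactants: 15 the cyclooctane-1,3-dione; 16 1-bromo-3-methylbut-2-ene
Product: 17 (6S,7S)-7-methyl-4,6-bis(3-methylbut-2-enyl)-7-(4-methylpent-3-enyl)cyclooctane-1,3-dione (epimers at C4)
Conditions: LiN(i-Pr)2 (2.2 equiv), THF–DMPU, −78 to −30 °C; then 16; NH4Cl (aq.)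
Reagents that add atoms: 1-bromo-3-methylbut-2-ene (16), CC(C)=CCBr
Why: γ-Alkylation of a 1,3-diketone dianion: after the enolate is formed the second lithiation should take place at the unhindered C8 methylene of 15 (C4 is neopentylic) and this most basic carbon is alkylated by the allylic bromide; the new centre is enolisable, forms as a mixture of epimers and becomes trigonal again in step 13.

Step 9
Reactants: 17 the 4-prenyl dione; 18 3-methylbut-2-enyl acetate
Product: 19 (6S,7S)-7-methyl-2,4,6-tris(3-methylbut-2-enyl)-7-(4-methylpent-3-enyl)cyclooctane-1,3-dione (C2 and C4 not defined)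
Conditions: Pd(PPh3)4 (5 mol%), DBU, THF, rt
Reagents that add atoms: 3-methylbut-2-enyl acetate (18), CC(C)=CCOC(C)=O
Why: Tsuji–Trost allylation: the 1,3-diketonate attacks the (1,1-dimethylallyl)palladium complex at its unsubstituted terminus and should give the C2-prenyl dione, any O-allyl product being re-ionised by zerovalent palladium; the C2 centre stays enolisable and is fixed only in step 11.

Step 10
Reactants: 19 the 2,4-diprenyl dione; 20 N-methoxy-N,2-dimethylpropanamide
Product: 21 (5R,6S)-5-methyl-2,6,8-tris(3-methylbut-2-enyl)-5-(4-methylpent-3-enyl)-4-(2-methylpropanoyl)cyclooctane-1,3-dione (C2, C4 and C8 not defined, enol forms)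
Conditions: LiN(i-Pr)2 (2.3 equiv), THF, −78 to 0 °C; then 20; NH4Cl (aq.)
Reagents that add atoms: N-methoxy-N,2-dimethylpropanamide (20), CC(C)C(=O)N(C)OC
Why: Acylation of the 1,3-diketone dianion (Weinreb-type ketone synthesis): the second lithiation can only take place at the C8 methylene of 19, the other α′ position (C4) being a methine, and addition to the N-methoxy-N-methylamide gives a chelated adduct that releases the ketone on work-up; the acylated carbon lies in a 1,3-diketone and is not stereodefined.

Step 11
Reactants: 21 the triketone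
Product: 22 (2R,5R,6S)-2-hydroxy-5-methyl-2,6,8-tris(3-methylbut-2-enyl)-5-(4-methylpent-3-enyl)-4-(2-methylpropanoyl)cyclooctane-1,3-dione (C4 and C8 not defined)
Conditions: KN(SiMe3)2 (2.1 equiv), THF, −78 °C; 3-phenyl-2-(phenylsulfonyl)oxaziridine; NH4Cl (aq.)
Reagents that add atoms: 3-phenyl-2-(phenylsulfonyl)oxaziridine, O=S(=O)(c1ccccc1)N1OC1c1ccccc1
Why: Electrophilic α-hydroxylation of the enolate by the N-sulfonyloxaziridine at C2, the other diketone carbon C4 being screened by the quaternary C5 and the isopropyl ketone; the enolate holds C8–C1–C2–C3–C4 in one plane and folds C5–C6–C7 to one side with prenyl and homoprenyl equatorial, the shape of a bicyclo[3.3.1]nonane-2,4-dione without its one-carbon bridge, so oxygen should enter from the face opposite this flap and set C2 as (R).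

Step 12
Reactants: 22 the hydroxy triketone; 23 1,1'-carbonyldiimidazole
Product: 24 (5R,6S,9aS)-5-methyl-6,8,9a-tris(3-methylbut-2-enyl)-5-(4-methylpent-3-enyl)-4-(2-methylpropanoyl)-5,6,7,8-tetrahydro-2H-cycloocta[d][1,3]dioxole-2,9(9aH)-dione (cyclic enol carbonate, C8 not defined)
Conditions: 4-(dimethylamino)pyridine (10 mol%), CH2Cl2, rt
Reagents that add atoms: 1,1'-carbonyldiimidazole (23), O=C(n1ccnc1)n1ccnc1
Why: Carbonylation with 1,1'-carbonyldiimidazole should join the tertiary hydroxyl and the enol oxygen of the adjacent 1,3-diketone in a five-membered cyclic carbonate (4-alkylidene-1,3-dioxolan-2-one, formed as carbonates are from 1,2-diols); no stereocentre changes.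

Step 13
Reactants: 24 the cyclic enol carbonate
Product: 25 (1R,3S,4R,5R,7S)-4-methyl-1,3,7-tris(3-methylbut-2-enyl)-4-(4-methylpent-3-enyl)-5-(2-methylpropanoyl)-8-oxabicyclo[5.2.1]decane-6,9,10-trione
Conditions: LiN(SiMe3)2 (1.2 equiv), THF, −78 to 0 °C; then NH4Cl (aq.)
Reagents that add atoms: none
Why: LiN(SiMe3)2 removes C8–H of 24 (the future C1–H, α to the ring ketone that becomes C10), the most acidic proton because the isobutyryl ketone is deactivated as a vinylogous carbonate, and the enolate carbon adds to the carbonate carbonyl; the tetrahedral intermediate then expels the enol oxygen as the stabilised 1,3-diketonate, so the carboxyl moves from oxygen to carbon. This is an intramolecular Claisen (Dieckmann-type) acylation of a ketone enolate by a carbonate, the reaction type used to close tetronic acids, run here as an anionic O-to-C carboxyl transfer. The γ-lactone ring (C1–C9–O8–C7–C10) closes in the 5-(enolendo)-exo-trig mode while the dioxolanone opens. The new quaternary centre C1 is controlled by C7: the carbonate carbon is held on O8, so it can reach only the enolate face on the same side as O8 and the bicycle must be cis-bridged, which gives (1R). The step needs C-acylation at C1 and not at the isobutyryl α-carbon, and loss of the enolate oxygen and not of O8; acidity should secure the first, leaving-group ability the second, and both are backed by the product being the only species that keeps the 1,3-diketone as its enolate, the thermodynamic sink of all reversible acyl transfers. Protonation on work-up should then give the more stable C5 epimer.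

**Compound list**

1 | 5-methylhex-4-enal | CC(C)=CCCC=O | starting material
2 | but-3-en-2-one | CC(=O)C=C | starting material
3 | (R)-2-(3-methylbut-2-enyl)-5-oxohexanal | O=C[C@@H](CC=C(C)C)CCC(C)=O | intermediate
4 | (R)-4-(3-methylbut-2-enyl)cyclohex-2-en-1-one | O=C1C=C[C@@H](CC=C(C)C)CC1 | intermediate
5 | methylmagnesium bromide | C[Mg]Br | starting material
6 | trimethyl{[(3R,4R)-3-methyl-4-(3-methylbut-2-enyl)cyclohex-1-en-1-yl]oxy}silane (methyl trans to prenyl) | C[Si](C)(C)OC1=C[C@H](C)[C@@H](CC=C(C)C)CC1 | intermediate (not isolated)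
7 | (R)-3-methyl-4-(3-methylbut-2-enyl)cyclohex-2-en-1-one | O=C1C=C(C)[C@@H](CC=C(C)C)CC1 | intermediate
8 | 5-bromo-2-methylpent-2-ene | CC(C)=CCCBr | starting material
9 | trimethyl{[(3R,4R)-3-methyl-4-(3-methylbut-2-enyl)-3-(4-methylpent-3-enyl)cyclohex-1-en-1-yl]oxy}silane | CC(C)=CCC[C@]1(C)[C@@H](CC=C(C)C)CCC(O[Si](C)(C)C)=C1 | intermediate (not isolated)
10 | (3S,4R)-3-methyl-4-(3-methylbut-2-enyl)-3-(4-methylpent-3-enyl)cyclohexan-1-one (homoprenyl trans to prenyl) | CC(C)=CCC[C@]1(C)[C@@H](CC=C(C)C)CCC(=O)C1 | intermediate
11 | trimethyl{[(4S,5S)-5-methyl-4-(3-methylbut-2-enyl)-5-(4-methylpent-3-enyl)cyclohex-1-en-1-yl]oxy}silane | CC(C)=CCC[C@]1(C)[C@@H](CC=C(C)C)CC=C(O[Si](C)(C)C)C1 | intermediate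
12 | dichloroacetyl chloride | O=C(Cl)C(Cl)Cl | starting material
13 | (3S,4S)-8,8-dichloro-3-methyl-4-(3-methylbut-2-enyl)-3-(4-methylpent-3-enyl)-1-(trimethylsilyloxy)bicyclo[4.2.0]octan-7-one (cis-fused, fusion carbons not defined) | CC(C)=CCC[C@]1(C)[C@@H](CC=C(C)C)CC2C(=O)C(Cl)(Cl)C2(O[Si](C)(C)C)C1 | intermediate
14 | (3S,4S)-3-methyl-4-(3-methylbut-2-enyl)-3-(4-methylpent-3-enyl)-1-(trimethylsilyloxy)bicyclo[4.2.0]octan-7-one (cis-fused, fusion carbons not defined) | CC(C)=CCC[C@]1(C)[C@@H](CC=C(C)C)CC2C(=O)CC2(O[Si](C)(C)C)C1 | intermediate (not isolated)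
15 | (5S,6R)-5-methyl-6-(3-methylbut-2-enyl)-5-(4-methylpent-3-enyl)cyclooctane-1,3-dione | CC(C)=CCC[C@]1(C)[C@@H](CC=C(C)C)CCC(=O)CC(=O)C1 | intermediate
16 | 1-bromo-3-methylbut-2-ene | CC(C)=CCBr | starting material
17 | (6S,7S)-7-methyl-4,6-bis(3-methylbut-2-enyl)-7-(4-methylpent-3-enyl)cyclooctane-1,3-dione (epimers at C4) | CC(C)=CCC[C@]1(C)[C@@H](CC=C(C)C)CC(CC=C(C)C)C(=O)CC(=O)C1 | intermediate
18 | 3-methylbut-2-enyl acetate | CC(C)=CCOC(C)=O | starting material
19 | (6S,7S)-7-methyl-2,4,6-tris(3-methylbut-2-enyl)-7-(4-methylpent-3-enyl)cyclooctane-1,3-dione (C2 and C4 not defined) | CC(C)=CCC[C@]1(C)[C@@H](CC=C(C)C)CC(CC=C(C)C)C(=O)C(CC=C(C)C)C(=O)C1 | intermediate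
20 | N-methoxy-N,2-dimethylpropanamide | CC(C)C(=O)N(C)OC | starting material
21 | (5R,6S)-5-methyl-2,6,8-tris(3-methylbut-2-enyl)-5-(4-methylpent-3-enyl)-4-(2-methylpropanoyl)cyclooctane-1,3-dione (C2, C4 and C8 not defined) | CC(C)=CCC[C@]1(C)[C@@H](CC=C(C)C)CC(CC=C(C)C)C(=O)C(CC=C(C)C)C(=O)C1C(=O)C(C)C | intermediate
22 | (2R,5R,6S)-2-hydroxy-5-methyl-2,6,8-tris(3-methylbut-2-enyl)-5-(4-methylpent-3-enyl)-4-(2-methylpropanoyl)cyclooctane-1,3-dione (C4 and C8 not defined) | CC(C)=CCC[C@]1(C)[C@@H](CC=C(C)C)CC(CC=C(C)C)C(=O)[C@](O)(CC=C(C)C)C(=O)C1C(=O)C(C)C | intermediate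
23 | 1,1'-carbonyldiimidazole | O=C(n1ccnc1)n1ccnc1 | starting material
24 | (5R,6S,9aS)-5-methyl-6,8,9a-tris(3-methylbut-2-enyl)-5-(4-methylpent-3-enyl)-4-(2-methylpropanoyl)-5,6,7,8-tetrahydro-2H-cycloocta[d][1,3]dioxole-2,9(9aH)-dione (C8 not defined, ring-cis enol double bond) | CC(C)=CCC[C@]1(C)[C@@H](CC=C(C)C)CC(CC=C(C)C)C(=O)[C@@]2(CC=C(C)C)OC(=O)OC2=C1C(=O)C(C)C | intermediate
25 | (1R,3S,4R,5R,7S)-4-methyl-1,3,7-tris(3-methylbut-2-enyl)-4-(4-methylpent-3-enyl)-5-(2-methylpropanoyl)-8-oxabicyclo[5.2.1]decane-6,9,10-trione | CC(C)=CCC[C@]1(C)[C@@H](CC=C(C)C)C[C@@]2(CC=C(C)C)C(=O)O[C@@](CC=C(C)C)(C(=O)[C@H]1C(=O)C(C)C)C2=O | target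

**Step count and risks**

Total steps: 13. Longest linear sequence: 13 steps (1 to 25); all other inputs are purchased reagents.

The three steps most likely to fail:

Step 11. The oxidant may approach the enolate from the side of the C5–C6–C7 flap, or oxidise the other diketone carbon (C4), so that oxygen ends up on the wrong face or the wrong carbon.

Step 13. Lithiation may occur at the isobutyryl α-carbon, or the amide base may open the strained enol carbonate, so that the carboxyl is delivered to the wrong carbon or lost. The fallback forms the same bond from an open-chain acyl donor with the competing site masked as its enolate. It sets out from 22: double deprotonation with NaN(SiMe3)2 and phenyl chloroformate at −78 °C should acylate the more basic tertiary alkoxide and give the phenyl carbonate F1, isolated after a cold acidic quench. LiN(SiMe3)2 (2.2 equiv) first parks the 1,3-diketone as its enolate and then forms the ring-ketone enolate, which closes onto the aryl carbonate (Dieckmann-type) and returns to the route at 25.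

Step 10. The hindered dianion may be quenched by proton transfer from the more acidic product, or may add too slowly to the hindered amide at the neopentylic carbon. The fallback replaces acyl transfer by an aldol addition and an oxidation. It sets out from 19: the same dianion adds to the small and more electrophilic 2-methylpropanal to give the β-hydroxy ketone F2. Dess–Martin oxidation, which leaves the trisubstituted alkenes alone, returns to the route at 21.

**Further compounds**

F1 | step 13 | phenyl carbonate of 22 (phenoxycarbonyl on the tertiary oxygen) | CC(C)=CCC[C@]1(C)[C@@H](CC=C(C)C)CC(CC=C(C)C)C(=O)[C@](OC(=O)Oc2ccccc2)(CC=C(C)C)C(=O)C1C(=O)C(C)C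
F2 | step 10 | (5R,6S)-4-(1-hydroxy-2-methylpropyl)-5-methyl-2,6,8-tris(3-methylbut-2-enyl)-5-(4-methylpent-3-enyl)cyclooctane-1,3-dione | CC(C)=CCC[C@]1(C)[C@@H](CC=C(C)C)CC(CC=C(C)C)C(=O)C(CC=C(C)C)C(=O)C1C(O)C(C)C
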